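**Target 21:** (1R,2S)-1-(3,4-dimethoxyphenyl)-2-{4-[(2S,3R,4S,5R)-5-(3,4-dimethoxyphenyl)-3,4-dimethyloxolan-2-yl]-2-methoxyphenoxy}propan-1-ol.
**Labels used:** ring A = side-chain dimethoxyphenyl; ring B = central trisubstituted benzene; ring C = oxolane (O1, C2–C5; ring B on C2, ring D on C5); ring D = dimethoxyphenyl on C5; side chain C1' (carbinol), C2' (ether carbon).

## The problem

- 21 is a sesquineolignan. Ring C carries ring B at C2, ring D at C5 and methyl groups at C3 and C4. The para oxygen of ring B is the ether oxygen on C2' of a 1-arylpropan-1-ol chain whose carbinol carbon C1' bears ring A.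
- Ring C is all-cis (2S,3R,4S,5R): both arenes and both methyl groups stand on one face. This is the most crowded and least stable arrangement of the ring, so it has to be made under kinetic control and then kept away from anything that lets it equilibrate.
- The diaryl oxolane would be meso if rings B and D were alike. The absolute configuration of its four centres is therefore defined only by which arene carries the side chain. Any plan that forms C2 and C5 in one event from near-identical halves, or joins a racemic or meso core to the chiral chain, ends in diastereomers that differ only across a para-phenylene spacer and cannot be expected to separate.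
- The two arenes must therefore enter one after the other, each under stereocontrol from a neighbouring centre.
- The side chain is erythro (1'R,2'S) and independent of ring C: C2' can come from the chiral pool and control C1' by 1,2-induction.
- Sensitive points:
  - C2–O and C5–O are para-alkoxybenzylic ether bonds that ionise under protic or Lewis acid and reclose trans.
  - C3 can epimerise while C2 is a carbonyl carbon.
  - The benzylic C1' hydroxyl would be ionised and deoxygenated by acid and silane.
  - C2' is enolisable at the α-aryloxy ketone stage.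
- The feature that opens the route: H-2, H-3, H-4 and H-5 all lie on the same face of ring C. Each of these four C–H bonds can therefore be made by adding hydrogen to a flat ring carbon from the face opposite an aryl group already present. One stereocentre, the aryl carbinol carbon C5, can thus set C3 and C4 (H2 to the C3=C4 bond of a planar furan-2(5H)-one) and, with them, C2 (hydride to a C2 oxocarbenium ion).

## Retrosynthesis

**C1'–H (21 ⇒ 20).** The last bond formed is C1'–H, from ketone 20. This keeps the ionisable benzylic hydroxyl out of every acidic and organometallic step and lets C2' control C1'. 20 has one stereocentre fewer. The forward reduction must pass through a chelate between the carbonyl and aryloxy oxygens to give the erythro isomer.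

**C2'–O(aryl) (20 ⇒ 14 + 19).** The ether bond is cut to phenol 14 and α-keto tosylate 19. Carbonyl activation makes SN2 at this secondary carbon fast, whereas displacement at an unactivated secondary carbinol next to a benzylic centre would be slow. The cut divides the molecule into the oxolane core and a three-step chiral-pool fragment: 19 comes from methyl (R)-lactate 15 through Weinreb amide 16 and hydroxy ketone 18, with ring A from Grignard reagent 17. The forward step needs clean inversion without enolisation.

**C2–H (14 ⇒ 13 ⇒ 11).** After removal of the silyl group (14 from 13), the C2–H bond is cut: 13 comes from lactol 11 through oxocarbenium ion 12. Closing the ring instead by C–O bond formation from a 1,4-diol would pass through a benzylic cation and give the trans isomer. Here hydride must come from the face away from the three cis substituents, which puts ring B on their side. The step must run cold so that the kinetic product survives.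

**C2–C(ring B) (11 ⇒ 7 + 9).** The aryl–C2 bond is cut to lactone 7 and aryllithium 10, made from bromide 9 (from bromophenol 8). This is the point at which the two arenes become different: ring D is already in 7, and ring B arrives with its phenol masked. 7 has three stereocentres and one arene.

**C3–H and C4–H (7 ⇒ 6), the key cut.** Both bonds are cut at once: 7 comes from butenolide 6, which is flat except for C5. The neighbouring cuts are worse: C3–CH3 by enolate methylation would deliver the methyl anti to the C4 methyl, and C4–C5 by aldol chemistry needs an auxiliary. Syn-addition to the ring alkene makes the methyl groups cis to each other, and the C5 aryl group sends hydrogen to the other face. The precursor has one stereocentre instead of three.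

**C4–CH3 and C3–C2 (6 ⇒ 3).** 6 comes from propargylic alcohol 3 by alkoxide-directed anti-addition of a methyl–magnesium bond across the alkyne (chelate 4), carboxylation of the carbon–magnesium bond and lactonisation of hydroxy acid 5. The alkyne methyl becomes the C3 methyl. The chelate fixes the geometry of the tetrasubstituted alkene, and C5 is not touched.

**C5–C4 (3 ⇒ 1 + 2).** 3 comes from aldehyde 1 and propyne 2 by catalytic enantioselective alkynylation. This is the only stereocentre of ring C that needs a chiral catalyst, and both partners are bulk chemicals.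

## Roads not taken

Alternative 1: The obvious route cuts C4–C5 by an auxiliary-controlled syn-aldol (Bu2BOTf, N-propionyl oxazolidinone) on 1 to give A1. A1 is homologated by one carbon and lactonised to the 4,5-cis lactone A2, C3–CH3 is made by enolate methylation, and the same aryl addition and reduction follow. The methylation enters anti to the C4 methyl and C5 aryl groups and gives the 3,4-trans lactone A3, the wrong C3 epimer for an all-cis ring, so a further deprotonation and kinetic protonation is needed. With the stoichiometric auxiliary and the homologation this is several steps longer than the butenolide route, which gets C3 and C4 right in one hydrogen addition and uses a catalyst for C5.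

Alternative 2: Dearomatising hydrogenation of the 2,5-diaryl-3,4-dimethylfuran A4 (over Rh/Al2O3 or Pd/C) would set all four ring centres in one syn-addition and is the shortest way to the all-cis relative configuration. But A4 is achiral and its faces differ only through a remote benzyl/methyl label, so the product (after debenzylation) is 14 with an equal amount of its enantiomer A5. The symmetric variant gives the meso bisphenol A6, whose desymmetrisation would ask a reagent to tell apart two phenols about 6 Å from the nearest stereocentre. Coupling with 19 would then give two diastereomers that differ only remotely. The chosen plan keeps the idea (all ring C–H bonds from one face) but brings the arenes in one at a time, so each hydrogen delivery is governed by a neighbouring centre.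

Alternative 3: Catalytic desymmetrisation of meso-2,3-dimethylsuccinic anhydride A7 by an arylzinc reagent ([Rh(cod)Cl]2 with a phosphinooxazoline ligand) would form the ring D–carbonyl bond, set C3 and C4 together in keto acid A8, and label the two termini. C5 must then be made by reducing the aryl ketone next to the C4 stereocentre. Felkin–Anh delivery of hydride leads to the 4,5-trans lactone A9; the 4,5-cis isomer needed here would require an anti-Felkin reduction or an invertive lactonisation at an ionisable benzylic carbinol. The chosen plan reverses the order: C5 is made first by catalysis, and C3 and C4 are made relative to it from the open face, where substrate control works in the required direction.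

Key step: step 3

Assumption (remark on the chemistry): the zinc–ProPhenol alkynylation is taken to give the (S)-carbinol with the (R,R)-ligand, as with related aryl aldehydes; if propyne gives the opposite sense, the (S,S)-ligand is used and nothing else changes.

## Route

Step 1
Reactants: 1 3,4-dimethoxybenzaldehyde; 2 propyne
Product: 3 (S)-1-(3,4-dimethoxyphenyl)but-2-yn-1-ol
Conditions: 2 (3 equiv), Me2Zn (3 equiv), (R,R)-ProPhenol (10 mol%), Ph3P=O (20 mol%), toluene, 0 °C; aq. NH4Cl
Reagents that add atoms: none
Why: Catalytic enantioselective alkynylation of an aryl aldehyde by an alkynylzinc held in the chiral pocket of the dinuclear zinc–ProPhenol complex; the ligand antipode fixes the aldehyde face and so C5, the one ring stereocentre that comes from a chiral catalyst.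

Step 2
Reactants: 3
Product: 6 (S)-5-(3,4-dimethoxyphenyl)-3,4-dimethylfuran-2(5H)-one, via alkenylmagnesium chelate 4 (not isolated), via (Z)-hydroxy acid 5 (not isolated)
Conditions: MeMgCl (4 equiv), CuI (10 mol%), THF/toluene, 0 → 60 °C; CO2 (1 atm), −20 → 20 °C; aq. citric acid, 0 °C
Reagents that add atoms: methylmagnesium chloride, C[Mg]Cl; carbon dioxide, O=C=O
Why: Copper-catalysed, alkoxide-directed anti-carbomagnesiation of a propargylic alcohol puts CH3 on the proximal alkyne carbon and magnesium on the distal carbon cis to the carbinol (five-membered chelate 4); carboxylation of the C–Mg bond and mild acid lactonisation of 5 give the butenolide with both methyl groups in place, and C5 is not touched.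

Step 3
Reactants: 6
Product: 7 (3R,4S,5R)-5-(3,4-dimethoxyphenyl)-3,4-dimethyloxolan-2-one
Conditions: H2 (50 bar), 5% Rh/Al2O3, EtOAc, 25 °C
Reagents that add atoms: none
Why: Heterogeneous syn-hydrogenation: the nearly planar butenolide adsorbs on the rhodium surface through the face of C3=C4 that is not covered, and both hydrogens are transferred to that face. The closest known reaction type is the hydrogenation of γ-substituted α,β-dimethylbutenolides to all-cis γ-lactones. No ring is closed. The new stereocentres C3 and C4 are both controlled by C5: ring D is the only substituent out of the ring plane, so hydrogen enters anti to it and both methyl groups end up on the side of ring D (3R,4S,5R; the label of C5 changes from S to R only because C4 loses CIP rank on saturation). The cis relation of C3 and C4 follows from syn-addition to a ring alkene. The step needs facial selectivity (secured by the C5 aryl group), chemoselectivity over hydrogenolysis of the benzylic, allylic C5–O bond (rhodium on alumina in neutral ethyl acetate instead of palladium) and over arene saturation (room temperature, electron-rich arenes react slowly). The all-cis lactone is the kinetic product, so base is excluded to keep C3, which is α to the carbonyl, from epimerising.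

Step 4
Reactants: 8 4-bromo-2-methoxyphenol
Product: 9 (4-bromo-2-methoxyphenoxy)(tert-butyl)dimethylsilane
Conditions: TBSCl, imidazole, DMF, 25 °C
Reagents that add atoms: tert-butyldimethylsilyl chloride, CC(C)(C)[Si](C)(C)Cl
Why: Standard silylation of a phenol; the silyl ether tolerates bromine–lithium exchange (lithium para to oxygen, so no silyl migration) and BF3·OEt2 at −78 °C, and is later removed by fluoride without acid or hydrogen.

Step 5
Reactants: 9; 7
Product: 11 (3R,4S,5R)-2-{4-[(tert-butyldimethylsilyl)oxy]-3-methoxyphenyl}-5-(3,4-dimethoxyphenyl)-3,4-dimethyloxolan-2-ol (anomer mixture), via aryllithium 10 (not isolated)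
Conditions: 9, n-BuLi, THF, −78 °C; then 7, −78 °C; aq. NH4Cl
Reagents that add atoms: none
Why: Bromine–lithium exchange followed by 1,2-addition of the aryllithium to the lactone carbonyl, which stops at the lithium hemiketal at −78 °C; addition should outrun enolisation so C3 stays cis, and this is where ring B is introduced separately from ring D.

Step 6
Reactants: 11
Product: 13 tert-butyl{4-[(2S,3R,4S,5R)-5-(3,4-dimethoxyphenyl)-3,4-dimethyloxolan-2-yl]-2-methoxyphenoxy}dimethylsilane, via oxocarbenium ion 12 (not isolated)
Conditions: Et3SiH (5 equiv), BF3·OEt2 (2 equiv), CH2Cl2, −78 °C; aq. NaHCO3 quench at −78 °C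
Reagents that add atoms: none
Why: Ionic hydrogenation of a cyclic hemiketal: BF3·OEt2 ionises C2–OH to the aryl-stabilised oxocarbenium ion 12 and Et3SiH delivers hydride to C2 from the face opposite the C3 methyl, C4 methyl and C5 aryl groups, which forces ring B onto their face (2S, all-cis); the low temperature is meant to preserve this kinetic outcome.

Step 7
Reactants: 13
Product: 14 4-[(2S,3R,4S,5R)-5-(3,4-dimethoxyphenyl)-3,4-dimethyloxolan-2-yl]-2-methoxyphenol
Conditions: TBAF, THF, 0 °C; aq. NH4Cl
Reagents that add atoms: none
Why: Fluoride cleavage of the aryl silyl ether under non-acidic conditions leaves the acid-labile all-cis bis-benzylic ether untouched.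

Step 8
Reactants: 15 methyl (R)-lactate
Product: 16 (R)-2-hydroxy-N-methoxy-N-methylpropanamide
Conditions: MeNHOMe·HCl (2.5 equiv), i-PrMgCl (5 equiv), THF, −20 → 0 °C
Reagents that add atoms: N,O-dimethylhydroxylamine hydrochloride, CNOC.Cl
Why: Aminolysis of the ester by the chloromagnesium amide of N,O-dimethylhydroxylamine (Weinreb amide formation); the stereocentre is not enolised because the neighbouring oxygen is present as its alkoxide.

Step 9
Reactants: 16; 17 3,4-dimethoxyphenylmagnesium bromide
Product: 18 (R)-1-(3,4-dimethoxyphenyl)-2-hydroxypropan-1-one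
Conditions: 17 (2.5 equiv), THF, 0 °C; aq. NH4Cl
Reagents that add atoms: none
Why: Weinreb ketone synthesis: the first equivalent of Grignard reagent forms the alkoxide, the second adds once to give the chelated tetrahedral intermediate that collapses to the ketone only on work-up; the alkoxide protects C2' from enolisation.

Step 10
Reactants: 18
Product: 19 (R)-1-(3,4-dimethoxyphenyl)-1-oxopropan-2-yl 4-methylbenzenesulfonate
Conditions: TsCl, pyridine, CH2Cl2, 0 °C
Reagents that add atoms: 4-methylbenzenesulfonyl chloride, Cc1ccc(S(=O)(=O)Cl)cc1
Why: Sulfonylation of the secondary alcohol with retention; the resulting α-keto tosylate is a strongly activated SN2 electrophile.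

Step 11
Reactants: 14; 19
Product: 20 (S)-1-(3,4-dimethoxyphenyl)-2-{4-[(2S,3R,4S,5R)-5-(3,4-dimethoxyphenyl)-3,4-dimethyloxolan-2-yl]-2-methoxyphenoxy}propan-1-one
Conditions: BEMP (1.2 equiv), CH2Cl2, 20 °C
Reagents that add atoms: none
Why: Williamson-type SN2 displacement of the α-keto sulfonate by the phenoxide with inversion (R to S at C2'); the non-nucleophilic phosphazene base BEMP (2-tert-butylimino-2-diethylamino-1,3-dimethylperhydro-1,3,2-diazaphosphorine) in a non-polar solvent is meant to keep enolisation of 19 and 20 slow.

Step 12
Reactants: 20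
Product: 21 (1R,2S)-1-(3,4-dimethoxyphenyl)-2-{4-[(2S,3R,4S,5R)-5-(3,4-dimethoxyphenyl)-3,4-dimethyloxolan-2-yl]-2-methoxyphenoxy}propan-1-ol
Conditions: Zn(BH4)2, Et2O, −30 → 0 °C; aq. NH4Cl
Reagents that add atoms: none
Why: Chelation-controlled (Cram-chelate) reduction: zinc bridges the carbonyl oxygen and the aryloxy oxygen, hydride enters past H instead of CH3 of C2', and the anti (erythro) 1'R,2'S alcohol should result; nothing else in 20 is reduced by borohydride.

## Compound list

1 | 3,4-dimethoxybenzaldehyde | COc1ccc(C=O)cc1OC | starting material
2 | propyne | CC#C | starting material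
3 | (S)-1-(3,4-dimethoxyphenyl)but-2-yn-1-ol | COc1ccc([C@H](O)C#CC)cc1OC | intermediate
4 | (S)-5-(3,4-dimethoxyphenyl)-3,4-dimethyl-2,5-dihydro-1,2-oxamagnesole (chelated alkenylmagnesium alkoxide, further ligands omitted) | CC1=C(C)[C@H](c2ccc(OC)c(OC)c2)O[Mg]1 | intermediate
5 | (S,Z)-4-(3,4-dimethoxyphenyl)-4-hydroxy-2,3-dimethylbut-2-enoic acid (magnesium salt before acidification) | C/C(C(=O)O)=C(\C)[C@@H](O)c1ccc(OC)c(OC)c1 | intermediate
6 | (S)-5-(3,4-dimethoxyphenyl)-3,4-dimethylfuran-2(5H)-one | O=C1O[C@@H](c2ccc(OC)c(OC)c2)C(C)=C1C | intermediate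
7 | (3R,4S,5R)-5-(3,4-dimethoxyphenyl)-3,4-dimethyloxolan-2-one (all-cis) | O=C1O[C@@H](c2ccc(OC)c(OC)c2)[C@@H](C)[C@H]1C | intermediate
8 | 4-bromo-2-methoxyphenol | COc1cc(Br)ccc1O | starting material
9 | (4-bromo-2-methoxyphenoxy)(tert-butyl)dimethylsilane | COc1cc(Br)ccc1O[Si](C)(C)C(C)(C)C | intermediate
10 | {4-[(tert-butyldimethylsilyl)oxy]-3-methoxyphenyl}lithium | COc1cc([Li])ccc1O[Si](C)(C)C(C)(C)C | intermediate
11 | (3R,4S,5R)-2-{4-[(tert-butyldimethylsilyl)oxy]-3-methoxyphenyl}-5-(3,4-dimethoxyphenyl)-3,4-dimethyloxolan-2-ol (anomer mixture) | COc1cc(C2(O)O[C@@H](c3ccc(OC)c(OC)c3)[C@@H](C)[C@H]2C)ccc1O[Si](C)(C)C(C)(C)C | intermediate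
12 | (3R,4S,5R)-2-{4-[(tert-butyldimethylsilyl)oxy]-3-methoxyphenyl}-5-(3,4-dimethoxyphenyl)-3,4-dimethyl-4,5-dihydro-3H-furan-1-ium (oxocarbenium ion) | COc1cc(C2=[O+][C@@H](c3ccc(OC)c(OC)c3)[C@@H](C)[C@H]2C)ccc1O[Si](C)(C)C(C)(C)C | intermediate
13 | tert-butyl{4-[(2S,3R,4S,5R)-5-(3,4-dimethoxyphenyl)-3,4-dimethyloxolan-2-yl]-2-methoxyphenoxy}dimethylsilane | COc1cc([C@H]2O[C@@H](c3ccc(OC)c(OC)c3)[C@@H](C)[C@H]2C)ccc1O[Si](C)(C)C(C)(C)C | intermediate
14 | 4-[(2S,3R,4S,5R)-5-(3,4-dimethoxyphenyl)-3,4-dimethyloxolan-2-yl]-2-methoxyphenol | COc1cc([C@H]2O[C@@H](c3ccc(OC)c(OC)c3)[C@@H](C)[C@H]2C)ccc1O | intermediate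
15 | methyl (R)-lactate | C[C@@H](O)C(=O)OC | starting material
16 | (R)-2-hydroxy-N-methoxy-N-methylpropanamide | C[C@@H](O)C(=O)N(C)OC | intermediate
17 | 3,4-dimethoxyphenylmagnesium bromide (solution in THF) | COc1ccc([Mg]Br)cc1OC | starting material
18 | (R)-1-(3,4-dimethoxyphenyl)-2-hydroxypropan-1-one | C[C@@H](O)C(=O)c1ccc(OC)c(OC)c1 | intermediate
19 | (R)-1-(3,4-dimethoxyphenyl)-1-oxopropan-2-yl 4-methylbenzenesulfonate | C[C@@H](OS(=O)(=O)c1ccc(C)cc1)C(=O)c1ccc(OC)c(OC)c1 | intermediate
20 | (S)-1-(3,4-dimethoxyphenyl)-2-{4-[(2S,3R,4S,5R)-5-(3,4-dimethoxyphenyl)-3,4-dimethyloxolan-2-yl]-2-methoxyphenoxy}propan-1-one | COc1ccc(C(=O)[C@H](C)Oc2ccc([C@H]3O[C@@H](c4ccc(OC)c(OC)c4)[C@@H](C)[C@H]3C)cc2OC)cc1OC | intermediate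
21 | (1R,2S)-1-(3,4-dimethoxyphenyl)-2-{4-[(2S,3R,4S,5R)-5-(3,4-dimethoxyphenyl)-3,4-dimethyloxolan-2-yl]-2-methoxyphenoxy}propan-1-ol | COc1ccc([C@@H](O)[C@H](C)Oc2ccc([C@H]3O[C@@H](c4ccc(OC)c(OC)c4)[C@@H](C)[C@H]3C)cc2OC)cc1OC | target

## Step count and risks

Total: 12 steps. Longest linear sequence: 8 steps (1, 2, 3, 5, 6, 7, 11, 12). Step 4 and steps 8–10 are side branches that join at steps 5 and 11.

**Step 3 (key step).** Most likely failure: hydrogenolysis of the benzylic, allylic C5–O bond on the metal surface, or saturation of the tetrasubstituted alkene so slow that forcing conditions begin to reduce the arenes. Fallback, from 6 back to 7, replaces surface hydrogenation by 1,4-hydride addition and kinetic protonation. A copper hydride made from Cu(OAc)2, 1,2-bis(diphenylphosphino)benzene and PhMe2SiH adds hydride to C4 anti to ring D and gives the silyl ketene acetal F1. C3 of F1 is then protonated (acetic acid, −78 °C) from the same open face, anti to the C4 methyl group, which returns 7.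

**Step 1.** Most likely failure: low or reversed enantioselection, because propyne is the smallest alkyne and methyl transfer from Me2Zn competes. Fallback, from 1 to 3, uses asymmetric reduction instead of asymmetric addition. 1-Propynylmagnesium bromide adds to 1 to give the racemic carbinol (3 with its enantiomer F2). MnO2 oxidises it to the ynone F3. (S)-Alpine-Borane (Midland reduction, alkyne as the small group) then gives 3.

**Step 2.** Most likely failure: sluggish or unselective carbometalation of the internal alkyne, protonation instead of carboxylation of the hindered alkenylmagnesium, or acid-promoted ionisation of the doubly activated carbinol during lactonisation. Fallback, from 1 to 6, carries the carboxyl carbon in the alkyne from the start. Zinc–ProPhenol alkynylation of 1 with methyl propiolate gives the hydroxy ynoate F4. Syn-carbocupration with Me2CuLi at −78 °C and trapping of the alkenylcopper with MeI lead, after lactonisation on work-up, to 6.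

**Step 6.** Most likely failure: loss of H-3 from the oxocarbenium ion and reprotonation (scrambling of C3), or Lewis-acid opening of the C5–O bond with epimerisation towards a trans isomer. Fallback, from 11 to 13, uses a second surface hydrogenation instead of ionic reduction. Mild dehydration of 11 (MsCl, Et3N) gives the cyclic enol ether F5. H2 over Pd/C with a trace of Et3N adds to C2=C3 from the face opposite the C4 methyl group and ring D, setting C2 and C3 together.

**Step 11.** Most likely failure: enolisation of 19 or 20 by the base (loss of configuration at C2') or elimination of the sulfonate. Fallback, from 14 to 20, goes through an ester that resists enolisation. Mitsunobu reaction of 14 with 15 (PPh3, DIAD, inversion) gives the aryloxy ester F6. F6 is converted into the Weinreb amide F7 (MeNHOMe·HCl, i-PrMgCl), and F7 is treated with 17 to give 20.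

## Further compounds

F1 | step 3 | {[(4S,5R)-5-(3,4-dimethoxyphenyl)-3,4-dimethyl-4,5-dihydrofuran-2-yl]oxy}dimethyl(phenyl)silane | CC1=C(O[Si](C)(C)c2ccccc2)O[C@@H](c2ccc(OC)c(OC)c2)[C@H]1C
F2 | step 1 | (R)-1-(3,4-dimethoxyphenyl)but-2-yn-1-ol | COc1ccc([C@@H](O)C#CC)cc1OC
F3 | step 1 | 1-(3,4-dimethoxyphenyl)but-2-yn-1-one | COc1ccc(C(=O)C#CC)cc1OC
F4 | step 2 | methyl (S)-4-(3,4-dimethoxyphenyl)-4-hydroxybut-2-ynoate | COc1ccc([C@H](O)C#CC(=O)OC)cc1OC
F5 | step 6 | tert-butyl{4-[(4S,5R)-5-(3,4-dimethoxyphenyl)-3,4-dimethyl-4,5-dihydrofuran-2-yl]-2-methoxyphenoxy}dimethylsilane | COc1cc(C2=C(C)[C@H](C)[C@H](c3ccc(OC)c(OC)c3)O2)ccc1O[Si](C)(C)C(C)(C)C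
F6 | step 11 | methyl (S)-2-{4-[(2S,3R,4S,5R)-5-(3,4-dimethoxyphenyl)-3,4-dimethyloxolan-2-yl]-2-methoxyphenoxy}propanoate | COC(=O)[C@H](C)Oc1ccc([C@H]2O[C@@H](c3ccc(OC)c(OC)c3)[C@@H](C)[C@H]2C)cc1OC
F7 | step 11 | (S)-2-{4-[(2S,3R,4S,5R)-5-(3,4-dimethoxyphenyl)-3,4-dimethyloxolan-2-yl]-2-methoxyphenoxy}-N-methoxy-N-methylpropanamide | CON(C)C(=O)[C@H](C)Oc1ccc([C@H]2O[C@@H](c3ccc(OC)c(OC)c3)[C@@H](C)[C@H]2C)cc1OC
A1 | alternative 1 | (R)-4-benzyl-3-[(2R,3R)-3-(3,4-dimethoxyphenyl)-3-hydroxy-2-methylpropanoyl]oxazolidin-2-one | COc1ccc([C@H](O)[C@@H](C)C(=O)N2[C@H](Cc3ccccc3)COC2=O)cc1OC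
A2 | alternative 1 | (4S,5R)-5-(3,4-dimethoxyphenyl)-4-methyloxolan-2-one | O=C1O[C@@H](c2ccc(OC)c(OC)c2)[C@@H](C)C1
A3 | alternative 1 | (3S,4S,5R)-5-(3,4-dimethoxyphenyl)-3,4-dimethyloxolan-2-one | O=C1O[C@@H](c2ccc(OC)c(OC)c2)[C@@H](C)[C@@H]1C
A4 | alternative 2 | 2-[4-(benzyloxy)-3-methoxyphenyl]-5-(3,4-dimethoxyphenyl)-3,4-dimethylfuran | COc1ccc(-c2oc(-c3ccc(OCc4ccccc4)c(OC)c3)c(C)c2C)cc1OC
A5 | alternative 2 | 4-[(2R,3S,4R,5S)-5-(3,4-dimethoxyphenyl)-3,4-dimethyloxolan-2-yl]-2-methoxyphenol (enantiomer of 14) | COc1cc([C@@H]2O[C@H](c3ccc(OC)c(OC)c3)[C@H](C)[C@@H]2C)ccc1O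
A6 | alternative 2 | 4,4'-[(2R,3S,4R,5S)-3,4-dimethyloxolane-2,5-diyl]bis(2-methoxyphenol) (meso, all-cis) | COc1cc([C@H]2O[C@@H](c3ccc(O)c(OC)c3)[C@@H](C)[C@H]2C)ccc1O
A7 | alternative 3 | (3R,4S)-3,4-dimethyloxolane-2,5-dione (meso-2,3-dimethylsuccinic anhydride) | C[C@H]1C(=O)OC(=O)[C@H]1C
A8 | alternative 3 | (2R,3S)-4-(3,4-dimethoxyphenyl)-2,3-dimethyl-4-oxobutanoic acid | COc1ccc(C(=O)[C@@H](C)[C@H](C(=O)O)C)cc1OC
A9 | alternative 3 | (3R,4S,5S)-5-(3,4-dimethoxyphenyl)-3,4-dimethyloxolan-2-one | O=C1O[C@H](c2ccc(OC)c(OC)c2)[C@@H](C)[C@H]1C
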